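The cyclohexene is numbered C1 (bearing CH2OBz), C2 (=CH), C3 (OMe), C4 (OH), C5 (OBz), C6 (OH). The route rests on cutting C2–C3 and C4–C5: the cis-dioxygenated C3–C4 pair is an enediol ketal, 2,2-dimethyl-1,3-dioxole, and C2/C1/C6/C5 are C6/C5/C4/C3 of methyl coumalate, whose ester carbon becomes the CH2OBz carbon. One inverse-demand Diels–Alder reaction followed by loss of CO2 in the same flask forges both bonds, fixes the cis C3/C4 oxygens and leaves a C1=C2/C5=C6 diene; its C5=C6 bond is then dihydroxylated anti to the ketal. A lipase resolution supplies the enantiomer, and the C3 methyl ether comes from a palladium-catalysed opening of the C3/C4 cyclic carbonate.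

Key step: step 1

Assumptions and conventions: 2,2-dimethyl-1,3-dioxole is taken as a purchasable fine chemical (otherwise it is made by chlorination of 2,2-dimethyl-1,3-dioxolane and dehydrochlorination with KOtBu); racemic 3, 4 and 5 are drawn as the enantiomer that is carried on; α is the ring face of the C3 and C4 oxygens, β the face of the C5 and C6 oxygens.

Step 1
Reactants: 1 methyl coumalate; 2 2,2-dimethyl-1,3-dioxole
Product: 4 methyl 3α,4α-(isopropylidenedioxy)cyclohexa-1,5-diene-1-carboxylate (racemic), via bridged lactone cycloadduct 3 (not isolated)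
Conditions: 2 (1.5 equiv), toluene, solid NaHCO3, BHT (cat.), sealed tube, 60 °C then 100 °C (−CO2)
Reagents that add atoms: none
Why: Inverse-electron-demand Diels–Alder reaction: the electron-rich enediol ketal 2 adds across C3 and C6 of the electron-poor 2-pyrone 1 in a concerted, asynchronous [4+2] (the bond to pyrone C6 leading), and the bridged lactone 3 then loses CO2 by thermal retro-[4+2] to unveil the cyclohexa-1,5-diene. The closest known reaction type is the cycloaddition of ester-substituted 2-pyrones with enol ethers and ketene acetals followed by decarboxylation. The six-membered carbocycle is closed by intermolecular [4+2] cycloaddition, both new bonds (C2–C3 and C4–C5) forming suprafacially on each partner, and the lactone bridge is opened again by cycloreversion. C3 and C4 are the only stereocentres that survive: their cis relationship is dictated by the ring-constrained Z geometry of 2, endo/exo selectivity is irrelevant because both bridgeheads return to sp2, and absolute configuration is not controlled here (racemate, resolved in step 3). The step needs mono-addition and no aromatisation: the pyrone is far more electron-poor than the product diene and the volatile dienophile is used in small excess, while acid-free conditions keep the ketal oxygens from leaving to give a hydroxybenzoate.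

Step 2
Reactants: 4 methyl 3α,4α-(isopropylidenedioxy)cyclohexa-1,5-diene-1-carboxylate (racemic)
Product: 5 methyl 5β,6β-dihydroxy-3α,4α-(isopropylidenedioxy)cyclohex-1-ene-1-carboxylate (racemic)
Conditions: OsO4 (2 mol%), NMO (1.3 equiv), acetone/H2O (5:1), 0 °C to rt; aq. Na2SO3
Reagents that add atoms: osmium tetroxide O=[Os](=O)(=O)=O (catalytic oxygen carrier); N-methylmorpholine N-oxide C[N+]1([O-])CCOCC1; water O
Why: Catalytic OsO4 syn-dihydroxylation should take the more electron-rich disubstituted C5=C6 bond (C1=C2 is a deactivated acrylate) on the face anti to the adjacent C4 ketal oxygen, which sets C5 and C6 cis to each other and trans to C4.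

Step 3
Reactants: 5 methyl 5β,6β-dihydroxy-3α,4α-(isopropylidenedioxy)cyclohex-1-ene-1-carboxylate (racemic)
Product: 6 methyl 5β-acetoxy-6β-hydroxy-3α,4α-(isopropylidenedioxy)cyclohex-1-ene-1-carboxylate (single enantiomer, ring configured as in 11)
Conditions: Burkholderia cepacia lipase (immobilised), vinyl acetate (3 equiv), tBuOMe, 30 °C, to about half conversion; chromatographic separation from the unreacted antipodal diol
Reagents that add atoms: vinyl acetate CC(=O)OC=C
Why: Lipase-catalysed kinetic resolution by irreversible transesterification, no new stereocentre being formed: the usual empirical model for secondary alcohols (large group = ketal-bearing C4 side, medium group = C6 side) predicts acetylation of the equatorial C5–OH of the target-series enantiomer; a C6 acetate of the same enantiomer would converge in step 4, and should the enzyme prefer the antipode, the recovered diol is the target-series material and enters step 4 unchanged.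

Step 4
Reactants: 6 methyl 5β-acetoxy-6β-hydroxy-3α,4α-(isopropylidenedioxy)cyclohex-1-ene-1-carboxylate
Product: 7 1-(hydroxymethyl)-3α,4α-(isopropylidenedioxy)cyclohex-1-ene-5β,6β-diol
Conditions: iBu2AlH (7 equiv), CH2Cl2, −78 °C to 0 °C; aq. KNaC4H4O6
Reagents that add atoms: none
Why: iBu2AlH reduces the conjugated methyl ester by 1,2-hydride delivery to the primary allylic alcohol and cleaves the C5 acetate in the same operation, leaving the ketal and all stereocentres untouched.

Step 5
Reactants: 7 1-(hydroxymethyl)-3α,4α-(isopropylidenedioxy)cyclohex-1-ene-5β,6β-diol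
Product: 8 [5β-(benzoyloxy)-6β-hydroxy-3α,4α-(isopropylidenedioxy)cyclohex-1-en-1-yl]methyl benzoate
Conditions: BzCl (2.1 equiv), pyridine, CH2Cl2, −40 °C to −10 °C
Reagents that add atoms: benzoyl chloride O=C(Cl)c1ccccc1
Why: Kinetically controlled acylation should take the primary allylic hydroxyl first and then the equatorial C5–OH, leaving the pseudoaxial C6–OH, wedged between C5 and the substituted alkene carbon C1, free; low temperature and pyridine without DMAP suppress a third acylation and benzoyl migration.

Step 6
Reactants: 8 [5β-(benzoyloxy)-6β-hydroxy-3α,4α-(isopropylidenedioxy)cyclohex-1-en-1-yl]methyl benzoate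
Product: 9 [5β-(benzoyloxy)-3α,4α,6β-trihydroxycyclohex-1-en-1-yl]methyl benzoate
Conditions: AcOH/H2O (4:1), 40 °C; toluene azeotrope
Reagents that add atoms: none
Why: Acid-catalysed hydrolysis of the cis-fused isopropylidene ketal frees the C3/C4 diol without base, so the benzoates should neither cleave nor migrate, and no stereocentre is involved.

Step 7
Reactants: 9 [5β-(benzoyloxy)-3α,4α,6β-trihydroxycyclohex-1-en-1-yl]methyl benzoate
Product: 10 [5β-(benzoyloxy)-3α,4α-(carbonyldioxy)-6β-hydroxycyclohex-1-en-1-yl]methyl benzoate
Conditions: CDI (1.1 equiv), CH2Cl2, 0 °C to rt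
Reagents that add atoms: 1,1'-carbonyldiimidazole O=C(n1ccnc1)n1ccnc1
Why: Only the cis-vicinal C3/C4 diol can close a five-membered cyclic carbonate by double nucleophilic acyl substitution on carbonyldiimidazole, the isolated, hindered C6–OH staying free; no C–O bond at a stereocentre is broken.

Step 8
Reactants: 10 [5β-(benzoyloxy)-3α,4α-(carbonyldioxy)-6β-hydroxycyclohex-1-en-1-yl]methyl benzoate
Product: 11 [(3R,4R,5R,6R)-5-(benzoyloxy)-4,6-dihydroxy-3-methoxycyclohex-1-en-1-yl]methyl benzoate
Conditions: Pd(PPh3)4 (5 mol%), Et3B (10 mol%), MeOH/THF (1:3), 0 °C to rt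
Reagents that add atoms: methanol CO
Why: Tsuji–Trost-type decarboxylative allylic etherification: zerovalent palladium ionises the allylic C3–O bond of the carbonate anti to the leaving oxygen, CO2 is lost, and methanol (delivered through a boron ate complex on the C4 alkoxide) attacks the allyl terminus C3 anti to palladium, the other terminus C1 being fully substituted, so the methyl ether forms with net retention, cis to the freed C4–OH.

Compound list
1 | methyl coumalate (methyl 2-oxo-2H-pyran-5-carboxylate) | COC(=O)C1=COC(=O)C=C1 | starting material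
2 | 2,2-dimethyl-1,3-dioxole | CC1(C)OC=CO1 | starting material
3 | bridged lactone cycloadduct, methyl 7,8-cis-(isopropylidenedioxy)-3-oxo-2-oxabicyclo[2.2.2]oct-5-ene-6-carboxylate (racemic, endo isomer drawn) | CC1(C)O[C@@H]2[C@H]3OC(=O)[C@H](C=C3C(=O)OC)[C@@H]2O1 | intermediate (not isolated)
4 | methyl 3α,4α-(isopropylidenedioxy)cyclohexa-1,5-diene-1-carboxylate (racemic, (3R,4S) enantiomer drawn) | CC1(C)O[C@@H]2C=C(C(=O)OC)C=C[C@@H]2O1 | intermediate
5 | methyl 5β,6β-dihydroxy-3α,4α-(isopropylidenedioxy)cyclohex-1-ene-1-carboxylate (racemic, target-series enantiomer drawn) | CC1(C)O[C@@H]2C=C(C(=O)OC)[C@@H](O)[C@@H](O)[C@@H]2O1 | intermediate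
6 | methyl 5β-acetoxy-6β-hydroxy-3α,4α-(isopropylidenedioxy)cyclohex-1-ene-1-carboxylate (single enantiomer, ring configured as in 11) | CC1(C)O[C@@H]2C=C(C(=O)OC)[C@@H](O)[C@@H](OC(C)=O)[C@@H]2O1 | intermediate
7 | 1-(hydroxymethyl)-3α,4α-(isopropylidenedioxy)cyclohex-1-ene-5β,6β-diol (ring configured as in 11) | CC1(C)O[C@@H]2C=C(CO)[C@@H](O)[C@@H](O)[C@@H]2O1 | intermediate
8 | [5β-(benzoyloxy)-6β-hydroxy-3α,4α-(isopropylidenedioxy)cyclohex-1-en-1-yl]methyl benzoate | CC1(C)O[C@@H]2C=C(COC(=O)c3ccccc3)[C@@H](O)[C@@H](OC(=O)c3ccccc3)[C@@H]2O1 | intermediate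
9 | [5β-(benzoyloxy)-3α,4α,6β-trihydroxycyclohex-1-en-1-yl]methyl benzoate | O[C@@H]1C=C(COC(=O)c2ccccc2)[C@@H](O)[C@@H](OC(=O)c2ccccc2)[C@@H]1O | intermediate
10 | [5β-(benzoyloxy)-3α,4α-(carbonyldioxy)-6β-hydroxycyclohex-1-en-1-yl]methyl benzoate (C3/C4 cyclic carbonate) | O=C1O[C@@H]2C=C(COC(=O)c3ccccc3)[C@@H](O)[C@@H](OC(=O)c3ccccc3)[C@@H]2O1 | intermediate
11 | [(3R,4R,5R,6R)-5-(benzoyloxy)-4,6-dihydroxy-3-methoxycyclohex-1-en-1-yl]methyl benzoate | CO[C@@H]1C=C(COC(=O)c2ccccc2)[C@@H](O)[C@@H](OC(=O)c2ccccc2)[C@@H]1O | target

Total step count: 8. Longest linear sequence: 8 steps (1 and 2 to 11).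

Steps most likely to fail

Step 8. The allylpalladium chemistry may go astray through competing ionisation of the primary allylic benzoate, β-hydride elimination of the allylpalladium intermediate to a ketone, or benzoyl migration onto the transient C4 alkoxide. Fallback, from 9 back to 11: direct O-methylation of triol 9 under non-basic conditions (Me3OBF4, 1,8-bis(dimethylamino)naphthalene, CH2Cl2, 0 °C), relying on steric differentiation. C3–OH is flanked only by the vinylic CH, whereas C4–OH lies between two oxygenated carbons and C6–OH between the benzoate-bearing C5 and the substituted C1. Regioisomeric ethers would be removed by chromatography. This fallback makes no new compound (F0).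

Step 5. Site selectivity between the two secondary hydroxyls may be poor, or a third acylation may occur. Fallback, from 7 back to 8: tBu2Si(OTf)2 and 2,6-lutidine in CH2Cl2 should bridge the 1,3-related primary and C6 hydroxyls as the six-membered di-tert-butylsilylene acetal F2, the five-membered alternative across C5/C6 being disfavoured. BzCl, pyridine and DMAP then acylate the only free hydroxyl to give the C5 benzoate F3. HF·pyridine in THF removes the silylene to give the diol monobenzoate F4. BzCl with 2,4,6-collidine at −78 °C acylates the primary hydroxyl selectively to give 8.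

Step 3. The enzyme may discriminate poorly between the enantiomers. Fallback, from 5 back to 7: esterification of racemic 5 with (S)-O-methylmandelic acid (DCC, DMAP cat., CH2Cl2, 0 °C) at the equatorial C5–OH gives two diastereomeric esters that are separated by chromatography or crystallisation. The diastereomer with the target-series ring configuration, the C5 (S)-O-methylmandelate F1, is submitted to the iBu2AlH conditions of step 4, which reduce the methyl ester and cleave the auxiliary ester to give 7.

Further compounds
F1 | step 3 | methyl 6β-hydroxy-3α,4α-(isopropylidenedioxy)-5β-[(S)-2-methoxy-2-phenylacetoxy]cyclohex-1-ene-1-carboxylate | CC1(C)O[C@@H]2C=C(C(=O)OC)[C@@H](O)[C@@H](OC(=O)[C@@H](OC)c3ccccc3)[C@@H]2O1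
F2 | step 5 | 7 with the primary and C6 oxygens bridged as a di-tert-butylsilylene acetal, C5–OH free | CC1(C)O[C@@H]2C=C(CO[Si](C(C)(C)C)(C(C)(C)C)O3)[C@@H]3[C@@H](O)[C@@H]2O1
F3 | step 5 | C5 benzoate of the silylene acetal F2 | CC1(C)O[C@@H]2C=C(CO[Si](C(C)(C)C)(C(C)(C)C)O3)[C@@H]3[C@@H](OC(=O)c4ccccc4)[C@@H]2O1
F4 | step 5 | 1-(hydroxymethyl)-6β-hydroxy-3α,4α-(isopropylidenedioxy)cyclohex-1-en-5β-yl benzoate | CC1(C)O[C@@H]2C=C(CO)[C@@H](O)[C@@H](OC(=O)c3ccccc3)[C@@H]2O1
F0 | step 8 | none | none
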